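If free catalyst treated both substrates alike, this racemate would end with a share of 0.5 as left-handed product, so I took that mark as the zero of my scale.

common to all: free catalyst 3.4 mM; racemization catalyst 0.25 mM

| run | left-handed substrate | right-handed substrate | reagent | temperature | remark | time |
|---|---|---|---|---|---|---|
| eta | 0.050 M | 0.050 M | 0.15 M | 25 °C | the very flask that is asked about, followed so far |  |
| epsilon | 0.034 M | 0.034 M | 0.15 M | 10 °C | run made earlier |  |
| flask | 0.050 M | 0.050 M | 0.150 M | 25 °C |  | 8.0 d |

| run | time / h | left-handed product / % |
|---|---|---|
| eta | 20.0 | 50 |
| eta | 40.0 | 53 |
| eta | 72.0 | 54 |
| eta | 96.0 | 53 |
| eta | 120 | 58 |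
| eta | 144 | 56 |
| epsilon | 6.00 | 16 |
| epsilon | 8.00 | 21 |
| epsilon | 12.0 | 26 |
| epsilon | 20.0 | 35 |
| epsilon | 30.0 | 41 |
| epsilon | 48.0 | 44 |
| epsilon | 96.0 | 52 |

(readings scatter by 1.5 percentage points)

- free catalyst is single-handed; left-handed substrate and right-handed substrate are mirror images of each other, charged as a racemate, each of them at the stated concentration
- what is taken out of left-handed product is counted as made
- "the catalyst" is free catalyst with its forms; racemization catalyst is a second catalyst
- additions bring no volume worth counting

- Sunday's: at 8.0 d add free catalyst, 50.0% of the amount charged, then wait 4.0 d
- Friday's: change nothing and wait 4.0 d more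
- Saturday's: at 8.0 d add reagent, 100% of the amount charged, then wait 4.0 d
- Monday's: at 8.0 d raise the temperature by 10 K, then wait 4.0 d
- Wednesday's: at 8.0 d take out 90% of the left-handed product then present, then wait 4.0 d

- left-handed product, in percent of the left-handed substrate and right-handed substrate together first charged, at 8.0 d
- which option adds most left-handed product ("none" when 2 percentage points or less is all one gets) (Sunday's / Friday's / Saturday's / Monday's / Wednesday's / none)
- left-handed product present, with what was taken out counted in, in percent of the left-handed substrate and right-handed substrate together first charged, after Friday's
- left-handed product present, with what was taken out counted in, in percent of the left-handed substrate and right-handed substrate together first charged, after Monday's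

My quantity was the lead, the points by which left-handed product stands above that mark once the curve has gone flat. As a reading it came to 5.2 percentage points, the mean of the eta readings from 72.0 h on; eta is the asked flask itself. A lead above zero means that right-handed substrate crossed over through the racemization catalyst, as in a dynamic kinetic resolution. Reagent was charged at 1.50 times the two substrates together, so by count it was no stopper, and I supposed that the remaining substrate had gone to right-handed product.

That gave me a first way to the answer: a level at 55.2%, the same at 8.0 d and at 12.0 d. My second way was a straight line through the eta readings at 40.0 h and 144 h, which gave 57.4% at 8.0 d and 60.2% at 12.0 d. The two ways share a reading, so their closeness at 8.0 d checked nothing. They parted on Friday's, where the line gained 2.8 points against a margin of 2 points and the level gained nothing. The line stood on a rise of 3 points whose own scatter was 2.1 points, and the reading at 96.0 h lay lower than the one at 72.0 h, so I judged that the line was following scatter. I committed to the level: 55.2% at 8.0 d, the same after Friday's and Monday's, and no option worth taking.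

The forecast gave 59% now, 63% after Friday's and 67% after Monday's, with Monday's as best, holding that “racemization is the bottleneck”. Its number for now stood above my level.

The flask gave 56.4% at 8.0 d, 56.4% after Friday's and 56.4% after Monday's, and the best option was none.

    left-handed substrate + racemization catalyst ⇌ right-handed substrate + racemization catalyst, rate k1*[racemization catalyst]*[left-handed substrate] forward; the back reaction follows from the equilibrium constant (k = 194 /M/h, Ea = 70.0 kJ/mol)
    reagent + free catalyst + right-handed substrate → free catalyst + right-handed product (k = 285 /M²/h, Ea = 44.0 kJ/mol)
    reagent + free catalyst + left-handed substrate → free catalyst + left-handed product (k = 470 /M²/h, Ea = 57.0 kJ/mol)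
    reagent ⇌ dormant form (K = 2.10, k = 0.00354 /h, Ea = 103 kJ/mol, ΔH = 19.0 kJ/mol)
    (constants at 25 °C)

At 192 h the flask held 56.4% left-handed product and 43.6% right-handed product, with 0.0059% and 0.0071% of the two substrates' own charges left, a lead of 6.4 points. I tried the lead on the neighbour charged with 0.037 M reagent. By count that reagent makes 37.0% product, and the level's share of it gives 20.4% left-handed product. In that neighbour 0.050% of the reagent remained, and left-handed product stood at 22.0% beside 14.1% right-handed product.

The data come from a simulation from invented constants, and the scatter is random.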